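At early times two runs with the same loading, [stray impurity] and temperature, but different charges of starting material and protic impurity, part at once: at 0.208 d Wednesday's run reads 2.7% and Thursday's 0%.

common to all: free enzyme 0.05 mol%; stray impurity 20 µM
- Wednesday's: starting material 0.050 M (in portions, 2); protic impurity 0.0071 M; temperature 15 °C; run made earlier; portions every 2.5 d
- Friday's: starting material 0.050 M (in portions, 2); protic impurity 0.019 M; temperature 30 °C; run made earlier; portions every 2.5 d
- Thursday's: starting material 0.021 M (in portions, 2); protic impurity 0.025 M; temperature 15 °C; run made earlier; portions every 2.5 d
- theta: starting material 0.050 M (in portions, 2); protic impurity 0.0250 M; at 20 °C until 40 h, from then on at 40 °C; the portions of starting material follow each other after 2.5 d, the first at the start; time 5.0 d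
- gamma: starting material 0.015 M (in portions, 2); protic impurity 0.00800 M; at 40 °C throughout; the portions of starting material follow each other after 2.5 d, the first at the start; time 5.0 d

Wednesday's run (percent of the starting material charged): time / d: product / % = 0.208: 2.7; 0.625: 6.7; 1.25: 12.2; 1.67: 15.4; 2.50: 21.4

Friday's run (percent of the starting material charged): time / h: product / % = 8.00: 8.9; 15.0: 14.1; 25.0: 19.5; 30.0: 21.0; 40.0: 23.3

Thursday's run (percent of the starting material charged): time / d: product / % = 0.208: 0; 0.417: 0.1; 0.625: 0.3; 1.25: 0.4; 2.50: 0.4

(each reading ± 0.3 percentage points)

- the flask that ends with the higher amount of product, in percent of the starting material charged, or "neither" when 2 percentage points or less lies between them (theta / gamma / neither)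
- final product, as a percentage of the starting material charged, in theta
- final product, as a percentage of the starting material charged, in gamma

- the earlier runs were read with a standard deviation of 0.3 percentage points
- steps under discussion: free enzyme -> unfolded enzyme; starting material + free enzyme -> product + free enzyme; free enzyme + stray impurity -> spent catalyst; starting material + protic impurity -> quenched substrate
- where the amount of starting material changes, what is given in equivalents or mol% on it follows

1. The puzzle: both runs hold 0.05 mol% of free enzyme at 15 °C, and Thursday's charge is 0.420 of Wednesday's. Yet Thursday's run ends at 0.4% against 21.4%, 53.5 times less product, and it reads the same at 1.25 d and 2.50 d.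

2. I take stray impurity to bind free enzyme one for one, a titration in which the limiting reagent may be either partner. The live margin is the loading times the whole charge, minus [stray impurity]; for theta it is 5.00 µM. Wednesday's margin is 5.00 µM, but Thursday's is −9.50 µM, so I read Thursday's product as a burst before the enzyme is bound.

3. Theta's margin equals Friday's 5.00 µM, so I expect about Friday's 23.3% from theta's first portion. Its second portion meets 40 °C, hotter than Friday's 30 °C, so I don't count on that portion.

4. Gamma's margin is −12.5 µM. Gamma's enzyme charge is less than its [stray impurity], so its margin is negative like Thursday's, and I take a burst near 0.4%, and theta gives more.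

5. The forecast says theta, with 45% (25% to 54%) for theta and 0.5% (0.1% to 2%) for gamma, on the ground that “The second portion meets no impurity”.

6. The flasks give theta as the higher: theta 22.7%, gamma 0.163%.

    free enzyme → unfolded enzyme (k = 3.50 × 10⁻⁶ min⁻¹, Ea = 251 kJ mol⁻¹)
    starting material + free enzyme → product + free enzyme, rate k2*[starting material]*[free enzyme]/(1 + ([starting material]/Km2)) (0.0560 M, k = 61.0 M⁻¹ min⁻¹, Ea = 50.0 kJ mol⁻¹)
    free enzyme + stray impurity → spent catalyst (k = 10000 M⁻¹ min⁻¹, Ea = 40.0 kJ mol⁻¹)
    starting material + protic impurity → quenched substrate (k = 0.00920 M⁻¹ min⁻¹, Ea = 74.0 kJ mol⁻¹)
    (constants at 20 °C)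

Gamma's stray impurity ends at 62.7% of its charge, and its margin gives 62.5%. Theta's free enzyme stands at 19.8% of the catalyst charged at 1.67 d, and its margin 5.00 µM over the charged 25.0 µM gives 20.0%. By 2.50 d theta's free enzyme is down to 0.973%, with unfolded enzyme at 19.0%. At 2.51 d, just after theta's second portion, the path to quenched substrate uses starting material 23 times as fast as the path to product.

(The readings stem from a simulated flask with made-up constants.)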